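## The problem

Compound 16 is a depside: two benzene rings joined only through an aryl ester, whose carbonyl carbon sits on C1 of ring A and whose oxygen sits on C4 of ring B. Ring B, a methyl 2-hydroxy-3,6-dimethylbenzoate unit, is the intact skeleton of atraric acid 8, so the work lies in ring A and in the ester link. Ring A is hexasubstituted (C1 ester carbonyl, C2 CH3, C3 OH, C4 OH, C5 CHO, C6 OH), and every substituent must be placed by regiocontrol alone. There is no stereocentre, so no centre has to control another. The ester carbonyl is flanked by the C2 methyl and the C6 oxygen, which makes a late acylation of the ring B phenol by a ring A acid slow, and polyhydroxybenzoic acids of this kind lose CO2 easily. Unmasked ring A is a hydroxyhydroquinone (C3-OH para to C6-OH, C3/C4 a catechol) bearing an aldehyde; it autoxidises in base, and the aryl ester and methyl ester are open to nucleophiles. The ring A oxygens therefore stay protected until a final acidic, non-oxidising step. The enabling feature is the triad C6(O)–C1(C=O)–C2(CH3): it is what remains when an aryl iodide with one ortho oxygen is methylated at its single ortho C–H and carbonylated at the carbon that carried iodine. The C2 methyl, the carbonyl carbon and the ring B oxygen can thus be attached in one palladium and norbornene relay to a ring that already holds C3 to C6.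

## Retrosynthesis

**16 to 15.** The last bonds cut are four O–CH2OCH3 bonds, leading back to the tetrakis(methoxymethyl) ether 15. Methoxymethyl (MOM) ethers are chosen because they direct lithiation, are inert to Cs2CO3, iodomethane and palladium, and leave under mild acid that the hindered depside ester tolerates. Benzyl ethers would need hydrogenolysis next to an aryl aldehyde, and methyl ethers would need boron halides that endanger the ester. The 2-hydroxyl of ring B is also carried as a MOM ether: a free, even chelated, phenol would be O-methylated or acylated under Cs2CO3 and iodomethane at 90 °C. Compound 15 has no free phenol and is not oxidation-prone.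

**15 to 7, 13 and 12 (key cut).** Three bonds are cut at once: C2–CH3, C1–C(=O) and C(=O)–O(ring B). The pieces are aryl iodide 7, iodomethane 13 and aryl formate 12, which supplies both carbon monoxide and the ring B phenolate. The neighbouring cut, through the ester C–O bond alone, would require a fully substituted ring A benzoic acid, made in many steps and coupled at a doubly ortho-hindered carbonyl. The chosen cut starts from a ring with only four substituents and builds the hindered ester on palladium. The forward reaction must methylate before it carbonylates and must do so at C2. It must also keep the released phenolate from being consumed by iodomethane.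

**7 to 6.** The C–I bond is cut. In 6 the position that becomes C1 of ring A is ortho to one MOM ether, para to a second and meta to the aldehyde. The only other free position is para to the aldehyde with a single ortho oxygen, so electrophilic iodination should go where needed. The reagent must be non-acidic because of the MOM groups.

**6 to 4 (through 5).** The C–CHO bond is cut. In 4 the hydrogen between the two 1,3-related MOM ethers is the most acidic and the best chelated, so ortho-lithiation to 5 and quenching with DMF places the aldehyde there. Electrophilic formylation would attack the other, more electron-rich position and is not an option.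

**4 to 2 and 3, and 2 to 1.** Three O–CH2 bonds are cut to benzene-1,2,4-triol 2 and chloromethyl methyl ether 3. Air-sensitive 2 is made fresh from its stable, cheap triacetate 1.

**12 to 11, 10, 9 and 8.** The O–CHO bond of 12 is cut to phenol 11. Because the 4-hydroxyl of 8 is the more reactive one, the 2-O-MOM group is installed by a short detour. Selective 4-O-benzylation gives 9, MOM protection of the chelated 2-hydroxyl with 3 gives 10, and hydrogenolysis gives 11. Each reaction is routine, and the sequence runs in parallel with the ring A branch.

## Roads not taken

**Alternative 1:** The cut runs through ring A bonds C1–C2 and C4–C5. tert-Butyl 3-oxobutanoate A1 would add as its carbanion to the β-carbon of methyl 2-(benzyloxy)but-2-enoate A2. Claisen closure of the acetyl methyl carbanion onto the methyl ester would then give the cyclohexane-1,3-dione A3, to be dehydrogenated later.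
- Merits: cheap acyclic inputs; every reaction type is established; the C1 carboxyl, C2 methyl and C3, C4 and C6 oxygens are placed by connectivity alone.
- Weak points: A2 is a reluctant Michael acceptor (donor oxygen at the α-carbon, methyl at the β-carbon). After A3 the route still needs dehydrogenation of a crowded 1,3-dione, formylation at C5, release of a decarboxylation-prone hindered acid, coupling of that acid to ring B, and protecting-group changes on several phenols.
- Comparison: this road is better in that nothing in it is untested. The chosen plan offers convergence, no change of oxidation level on an oxygen-rich ring, and a hindered ester made on palladium instead of from a free acid. Its longest sequence is expected to be shorter.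

**Alternative 2:** The cut runs through ring A bonds C1–C6 and C2–C3. The ring B butynoate A4 and the bis-silyloxy diene A5 would undergo a thermal [4+2] cycloaddition. Loss of methoxytrimethylsilane and acidic work-up would then give the depside A6, which has C4-OH and C6-OH free and the C3 oxygen as a 4-methoxybenzyl ether.
- Merits: highly convergent; the ester is made on a simple alkynoic acid, so no hindered coupling arises; the polarity of the diene fixes the regiochemistry; the whole route is probably shorter than the chosen one and uses only known reaction classes.
- Weak points: a β-methyl alkynoate is a sluggish dienophile, and A5, a 4-alkoxy ketene acetal diene, is heat- and moisture-sensitive and must react in its s-cis form. The aryl ester of A4 is an active ester that such a nucleophilic diene can acylate or add to without ring closure. A6 still lacks the C5 aldehyde, so a formylation must be run on a depside with three free phenols and an acid-labile ether.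
- Comparison: in step count and precedent this road is at least as good. The chosen plan carries the aldehyde in from the start, placed by lithiation on a simple arene, and avoids a forcing cycloaddition with a fragile diene. It pays with one unprecedented catalytic merger.

**Alternative 3:** The cut runs through ring A bonds C2–C3 and C4–C5. The 2-pyrone ester A7 and 2,2-dimethyl-1,3-dioxole A8 would be heated in a sealed vessel. Cycloaddition, loss of CO2 and dehydrogenation with DDQ in the same flask would give the benzodioxole depside A9.
- Merits: both catechol oxygens arrive together as one acetonide; ring B is attached beforehand; one operation delivers the arene.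
- Weak points: A7 carries a donor methoxy group and A8 is also electron-rich, so the cycloaddition is poorly matched and needs forcing conditions. A8 is volatile and must be prepared. After CO2 loss the cyclohexadiene can aromatize by eliminating one of its allylic C–O bonds instead of being dehydrogenated, which would lose a ring oxygen. A9 then still needs C5 formylation, cleavage of an aryl methyl ether and removal of the acetonide with Lewis acids that threaten the depside.
- Comparison: the cycloaddition itself is a known reaction class, which the chosen key step is not. The chosen plan needs no oxidation or elimination-prone intermediate and ends with one mild acid step instead of a boron halide deprotection.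

Key step: step 9

Remark: the target has no stereocentre, so no step needs stereocontrol. Hydrolysis of each methoxymethyl ether is balanced as giving formaldehyde and methanol.

## Route

Step 1
Reactants: 1 benzene-1,2,4-triyl triacetate (1,2,4-triacetoxybenzene)
Product: 2 benzene-1,2,4-triol
Conditions: HCl (cat.), degassed MeOH, reflux, Ar; evaporate, use at once
Reagents that add atoms: none
Why: Acid-catalysed methanolysis (transesterification) of the three aryl acetates; the acidic medium keeps the air-sensitive triol protonated, and methyl acetate leaves on evaporation.

Step 2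
Reactants: 2 benzene-1,2,4-triol; 3 chloromethyl methyl ether
Product: 4 1,2,4-tris(methoxymethoxy)benzene
Conditions: NaH, DMF, 0 °C; then 3, 0 °C → rt, Ar
Reagents that add atoms: chloromethyl methyl ether (3), COCCl
Why: Williamson-type O-alkylation of the phenoxides by the reactive α-chloro ether; strict exclusion of oxygen guards the electron-rich phenoxides until they are capped.

Step 3
Reactants: 4 1,2,4-tris(methoxymethoxy)benzene
Product: 6 2,3,6-tris(methoxymethoxy)benzaldehyde, via [2,3,6-tris(methoxymethoxy)phenyl]lithium 5 (not isolated)
Conditions: n-BuLi, TMEDA, THF, −20 → 0 °C; DMF, 0 °C → rt; H2O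
Reagents that add atoms: N,N-dimethylformamide, CN(C)C=O
Why: Directed ortho-metalation; the hydrogen between the two 1,3-related MOM ethers is acidified and chelated by both, as is known for 1,2,4-trialkoxybenzenes, and the aryllithium is formylated by DMF.

Step 4
Reactants: 6 2,3,6-tris(methoxymethoxy)benzaldehyde
Product: 7 3-iodo-2,5,6-tris(methoxymethoxy)benzaldehyde
Conditions: I2, CF3CO2Ag, NaHCO3, CHCl3, 0 °C → rt, dark
Reagents that add atoms: iodine, II
Why: Electrophilic aromatic iodination by the hypoiodite from I2 and CF3CO2Ag; the attacked carbon is ortho to one MOM ether, para to another and meta to the aldehyde, whereas the other free carbon is para to the aldehyde; NaHCO3 takes up the trifluoroacetic acid so the MOM ethers survive.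

Step 5
Reactants: 8 methyl 2,4-dihydroxy-3,6-dimethylbenzoate (atraric acid)
Product: 9 methyl 4-(benzyloxy)-2-hydroxy-3,6-dimethylbenzoate
Conditions: BnBr (1.05 equiv), K2CO3, acetone, reflux
Reagents that add atoms: benzyl bromide, BrCc1ccccc1
Why: Williamson etherification; the 2-hydroxyl is tied up in a hydrogen bond to the ester carbonyl, so one equivalent of benzyl bromide alkylates the more acidic, free 4-hydroxyl.

Step 6
Reactants: 9 methyl 4-(benzyloxy)-2-hydroxy-3,6-dimethylbenzoate; 3 chloromethyl methyl ether
Product: 10 methyl 4-(benzyloxy)-2-(methoxymethoxy)-3,6-dimethylbenzoate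
Conditions: NaH, DMF, 0 °C; then 3, 0 °C → rt
Reagents that add atoms: chloromethyl methyl ether (3), COCCl
Why: Irreversible deprotonation breaks the chelate, and the sodium phenoxide is O-alkylated by the α-chloro ether, the usual way to protect salicylate-type hydroxyls.

Step 7
Reactants: 10 methyl 4-(benzyloxy)-2-(methoxymethoxy)-3,6-dimethylbenzoate
Product: 11 methyl 4-hydroxy-2-(methoxymethoxy)-3,6-dimethylbenzoate
Conditions: H2 (1 atm), 10% Pd/C, EtOAc, rt
Reagents that add atoms: none
Why: Catalytic hydrogenolysis of the benzyl aryl ether; the MOM ether, methyl ester and arene are inert under these neutral conditions.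

Step 8
Reactants: 11 methyl 4-hydroxy-2-(methoxymethoxy)-3,6-dimethylbenzoate
Product: 12 methyl 4-(formyloxy)-2-(methoxymethoxy)-3,6-dimethylbenzoate
Conditions: HCO2H, Ac2O, 55 °C (gives acetic formic anhydride); then 11, NaOAc, THF, 0 °C → rt
Reagents that add atoms: formic acid, O=CO (delivered as acetic formic anhydride, CC(=O)OC=O)
Why: O-Formylation with a mixed anhydride, in which the phenol attacks the more electrophilic formyl carbonyl; the NaOAc buffer and absence of strong acid spare the MOM ether, and 12 is used without long storage.

Step 9
Reactants: 7 3-iodo-2,5,6-tris(methoxymethoxy)benzaldehyde; 13 iodomethane; 12 methyl 4-(formyloxy)-2-(methoxymethoxy)-3,6-dimethylbenzoate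
Product: 15 methyl 4-{[3-formyl-2,4,5-tris(methoxymethoxy)-6-methylbenzoyl]oxy}-2-(methoxymethoxy)-3,6-dimethylbenzoate, via caesium 4-(methoxycarbonyl)-3-(methoxymethoxy)-2,5-dimethylphenolate 14 (not isolated)
Conditions: Pd(OAc)2 (10 mol %), tri(2-furyl)phosphine (25 mol %), norbornene (2 equiv), Cs2CO3 (4 equiv), 13 (3 equiv), 12 (2.5 equiv, added over 8 h by syringe pump), toluene, 90 °C, sealed tube, Ar
Reagents that add atoms: iodomethane (13), CI
Why: Proposed new method: zerovalent palladium inserts into the C–I bond of 7, norbornene carbopalladation and carbonate-assisted C–H palladation at C2 (the only ortho C–H, made more acidic by the adjacent oxygen) give a five-membered aryl–norbornyl palladacycle, 13 adds oxidatively to this divalent palladium centre, and reductive elimination from tetravalent palladium forms the C2–CH3 bond. With both ortho positions now filled, β-carbon elimination expels norbornene and leaves a 2,6-disubstituted arylpalladium species. Cs2CO3 fragments formate 12 into carbon monoxide and phenolate 14; carbon monoxide inserts into the aryl–palladium bond and 14 attacks the acyl complex, forming the C1–C(=O) and C(=O)–O bonds and returning zerovalent palladium. The closest known reaction types are Catellani ortho-alkylation with ipso termination and palladium-catalysed aryloxycarbonylation of aryl iodides with aryl formates; their merger and palladation beside an alkoxy group are the untested parts. No ring closes and no stereocentre forms. The step needs the right order (methylation before carbonylation) and the right site (C2): norbornene cannot leave before C2 is substituted, C6 is blocked by its oxygen, and slow addition of 12 keeps carbon monoxide too scarce to intercept the first arylpalladium species. The MOM group on the ring B 2-oxygen, the non-polar solvent and the excess of 12 and 13 guard against O-methylation of 14 by 13.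

Step 10
Reactants: 15 methyl 4-{[3-formyl-2,4,5-tris(methoxymethoxy)-6-methylbenzoyl]oxy}-2-(methoxymethoxy)-3,6-dimethylbenzoate
Product: 16 methyl 4-[(3-formyl-2,4,5-trihydroxy-6-methylbenzoyl)oxy]-2-hydroxy-3,6-dimethylbenzoate
Conditions: conc. aq. HCl, i-PrOH/THF, 45 °C, Ar
Reagents that add atoms: none
Why: Acid-catalysed acetal hydrolysis of the four MOM ethers; the doubly ortho-substituted aryl ester and the hindered alcohol solvent disfavour transesterification, and acidic, oxygen-free conditions protect the liberated hydroxyhydroquinone.

## Compound list

1 | benzene-1,2,4-triyl triacetate (1,2,4-triacetoxybenzene) | CC(=O)Oc1ccc(OC(C)=O)c(OC(C)=O)c1 | starting material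
2 | benzene-1,2,4-triol | Oc1ccc(O)c(O)c1 | intermediate
3 | chloromethyl methyl ether | COCCl | starting material
4 | 1,2,4-tris(methoxymethoxy)benzene | COCOc1ccc(OCOC)c(OCOC)c1 | intermediate
5 | [2,3,6-tris(methoxymethoxy)phenyl]lithium | [Li]c1c(OCOC)ccc(OCOC)c1OCOC | intermediate (not isolated)
6 | 2,3,6-tris(methoxymethoxy)benzaldehyde | O=Cc1c(OCOC)ccc(OCOC)c1OCOC | intermediate
7 | 3-iodo-2,5,6-tris(methoxymethoxy)benzaldehyde | O=Cc1c(OCOC)c(I)cc(OCOC)c1OCOC | intermediate
8 | methyl 2,4-dihydroxy-3,6-dimethylbenzoate (atraric acid) | COC(=O)c1c(C)cc(O)c(C)c1O | starting material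
9 | methyl 4-(benzyloxy)-2-hydroxy-3,6-dimethylbenzoate | COC(=O)c1c(C)cc(OCc2ccccc2)c(C)c1O | intermediate
10 | methyl 4-(benzyloxy)-2-(methoxymethoxy)-3,6-dimethylbenzoate | COC(=O)c1c(C)cc(OCc2ccccc2)c(C)c1OCOC | intermediate
11 | methyl 4-hydroxy-2-(methoxymethoxy)-3,6-dimethylbenzoate | COC(=O)c1c(C)cc(O)c(C)c1OCOC | intermediate
12 | methyl 4-(formyloxy)-2-(methoxymethoxy)-3,6-dimethylbenzoate | COC(=O)c1c(C)cc(OC=O)c(C)c1OCOC | intermediate
13 | iodomethane | CI | starting material
14 | caesium 4-(methoxycarbonyl)-3-(methoxymethoxy)-2,5-dimethylphenolate | [Cs+].[O-]c1cc(C)c(C(=O)OC)c(OCOC)c1C | intermediate (not isolated)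
15 | methyl 4-{[3-formyl-2,4,5-tris(methoxymethoxy)-6-methylbenzoyl]oxy}-2-(methoxymethoxy)-3,6-dimethylbenzoate | COC(=O)c1c(C)cc(OC(=O)c2c(C)c(OCOC)c(OCOC)c(C=O)c2OCOC)c(C)c1OCOC | intermediate
16 | methyl 4-[(3-formyl-2,4,5-trihydroxy-6-methylbenzoyl)oxy]-2-hydroxy-3,6-dimethylbenzoate | COC(=O)c1c(C)cc(OC(=O)c2c(C)c(O)c(O)c(C=O)c2O)c(C)c1O | target

## Step count and least certain steps

Total step count: 10. Longest linear sequence: 6 steps (steps 1, 2, 3, 4, 9, 10, or equally steps 5, 6, 7, 8, 9, 10).

**Step 9 (key step, proposed new method).** Four things are most likely to go wrong: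
- Carbon monoxide may insert into the first arylpalladium species, or into the palladacycle, before the methyl group is in place. This gives ipso carbonylation without ortho-methylation.
- C–H palladation at C2 may fail, because that carbon is squeezed between the palladium-bearing carbon and a MOM ether.
- Phenolate 14 may be O-methylated by 13 faster than it is acylated on palladium.
- The ligand that suits the norbornene relay may be poor for the final acyl–oxygen bond formation.

The fallback uses known chemistry, sets out from 7, uses phenol 11 and iodomethane 13, and rejoins the route at 16.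
- The aldehyde of 7 is masked with 1,2-bis(trimethylsilyloxy)ethane and catalytic trimethylsilyl triflate in CH2Cl2 at −78 °C, giving 2-[3-iodo-2,5,6-tris(methoxymethoxy)phenyl]-1,3-dioxolane F1.
- Iodine–lithium exchange (n-BuLi, THF, −78 °C) and carboxylation with CO2 give 3-(1,3-dioxolan-2-yl)-2,4,5-tris(methoxymethoxy)benzoic acid F2.
- The lithium carboxylate of F2 is ortho-lithiated at its only ring hydrogen, which lies between the carboxylate and a MOM ether (s-BuLi, TMEDA, THF, −78 °C). Quenching with 13 gives 3-(1,3-dioxolan-2-yl)-2,4,5-tris(methoxymethoxy)-6-methylbenzoic acid F3.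
- Carbodiimide esterification with 11 (DCC, catalytic DMAP, CH2Cl2) gives methyl 4-{[3-(1,3-dioxolan-2-yl)-2,4,5-tris(methoxymethoxy)-6-methylbenzoyl]oxy}-2-(methoxymethoxy)-3,6-dimethylbenzoate F4.
- The acid treatment of step 10 removes the dioxolane together with the four MOM ethers and gives 16.

**Step 4.** The iodination may stall because the aldehyde deactivates the ring, or acid released during the substitution may strip the MOM ether next to the aldehyde. The fallback sets out from 6 and rejoins at 7, with the iodination done at the more electron-rich alcohol oxidation level.
- Reduction with NaBH4 in MeOH gives [2,3,6-tris(methoxymethoxy)phenyl]methanol F5.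
- N-Iodosuccinimide in MeCN at rt, with no acid, iodinates the same ortho/para-activated carbon and gives [3-iodo-2,5,6-tris(methoxymethoxy)phenyl]methanol F6.
- Oxidation with MnO2 in CH2Cl2 returns the aldehyde as 7.

**Step 10.** Cleavage of the most hindered MOM ether (on C3 of ring A) may be slow. Meanwhile released formaldehyde may alkylate the free carbon of ring B para to its hydroxyl, the aryl ester may be attacked by solvent, or the free hydroxyhydroquinone may be oxidised during a long reaction. The fallback sets out from 15 and rejoins at 16, replacing aqueous acid by anhydrous silyl transfer.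
- Bromotrimethylsilane in CH2Cl2 (−30 → 0 °C) is expected to exchange each MOM group for a trimethylsilyl group without liberating formaldehyde. The product is methyl 4-{[3-formyl-6-methyl-2,4,5-tris(trimethylsilyloxy)benzoyl]oxy}-3,6-dimethyl-2-(trimethylsilyloxy)benzoate F7.
- The aryl silyl ethers are hydrolysed on quenching with aqueous methanol to give 16.

## Further compounds

F1 | step 9 | 2-[3-iodo-2,5,6-tris(methoxymethoxy)phenyl]-1,3-dioxolane | COCOc1c(I)cc(OCOC)c(OCOC)c1C1OCCO1
F2 | step 9 | 3-(1,3-dioxolan-2-yl)-2,4,5-tris(methoxymethoxy)benzoic acid | COCOc1c(C(=O)O)cc(OCOC)c(OCOC)c1C1OCCO1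
F3 | step 9 | 3-(1,3-dioxolan-2-yl)-2,4,5-tris(methoxymethoxy)-6-methylbenzoic acid | COCOc1c(C(=O)O)c(C)c(OCOC)c(OCOC)c1C1OCCO1
F4 | step 9 | methyl 4-{[3-(1,3-dioxolan-2-yl)-2,4,5-tris(methoxymethoxy)-6-methylbenzoyl]oxy}-2-(methoxymethoxy)-3,6-dimethylbenzoate | COC(=O)c1c(C)cc(OC(=O)c2c(C)c(OCOC)c(OCOC)c(C3OCCO3)c2OCOC)c(C)c1OCOC
F5 | step 4 | [2,3,6-tris(methoxymethoxy)phenyl]methanol | OCc1c(OCOC)ccc(OCOC)c1OCOC
F6 | step 4 | [3-iodo-2,5,6-tris(methoxymethoxy)phenyl]methanol | OCc1c(OCOC)c(I)cc(OCOC)c1OCOC
F7 | step 10 | methyl 4-{[3-formyl-6-methyl-2,4,5-tris(trimethylsilyloxy)benzoyl]oxy}-3,6-dimethyl-2-(trimethylsilyloxy)benzoate | COC(=O)c1c(C)cc(OC(=O)c2c(C)c(O[Si](C)(C)C)c(O[Si](C)(C)C)c(C=O)c2O[Si](C)(C)C)c(C)c1O[Si](C)(C)C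
A1 | alternative 1 | tert-butyl 3-oxobutanoate | CC(=O)CC(=O)OC(C)(C)C
A2 | alternative 1 | methyl 2-(benzyloxy)but-2-enoate (either geometrical isomer) | CC=C(OCc1ccccc1)C(=O)OC
A3 | alternative 1 | tert-butyl 3-(benzyloxy)-2-methyl-4,6-dioxocyclohexane-1-carboxylate (mixture of diastereomers and enol tautomers) | CC1C(C(=O)OC(C)(C)C)C(=O)CC(=O)C1OCc1ccccc1
A4 | alternative 2 | methyl 4-(but-2-ynoyloxy)-2-hydroxy-3,6-dimethylbenzoate | CC#CC(=O)Oc1cc(C)c(C(=O)OC)c(O)c1C
A5 | alternative 2 | 1-methoxy-4-[(4-methoxybenzyl)oxy]-1,3-bis(trimethylsilyloxy)buta-1,3-diene (mixture of geometrical isomers) | COC(O[Si](C)(C)C)=CC(O[Si](C)(C)C)=COCc1ccc(OC)cc1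
A6 | alternative 2 | methyl 4-({4,6-dihydroxy-3-[(4-methoxybenzyl)oxy]-2-methylbenzoyl}oxy)-2-hydroxy-3,6-dimethylbenzoate | COC(=O)c1c(C)cc(OC(=O)c2c(C)c(OCc3ccc(OC)cc3)c(O)cc2O)c(C)c1O
A7 | alternative 3 | methyl 2-hydroxy-4-[(4-methoxy-2-methyl-6-oxo-6H-pyran-3-carbonyl)oxy]-3,6-dimethylbenzoate | COC(=O)c1c(C)cc(OC(=O)C2=C(C)OC(=O)C=C2OC)c(C)c1O
A8 | alternative 3 | 2,2-dimethyl-1,3-dioxole | CC1(C)OC=CO1
A9 | alternative 3 | methyl 2-hydroxy-4-[(6-methoxy-2,2,4-trimethyl-1,3-benzodioxole-5-carbonyl)oxy]-3,6-dimethylbenzoate | COC(=O)c1c(C)cc(OC(=O)c2c(C)c3OC(C)(C)Oc3cc2OC)c(C)c1O
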